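**Retrosynthetic overview**

1. The target comes from its 4'''-O-acetate 15 (step 9). Compound 15 comes from the 5,5''-dideoxy bis-flavanone 13 by making C5–O and C5''–O last. On rings A and A'', C5–H and C5''–H are the only C–H bonds peri to the C4 and C4'' carbonyls, because the other ortho carbons (C8a, C8a'') carry the ring oxygens O1 and O1''.
2. Without these two hydroxyls both halves are 5-unsubstituted flavanones, so each stereocentre is set by catalyst-controlled aryl addition to a chromone. C2–C1' comes from boronic acid 9 and 7-methoxychromone 12. C2''–C1''' comes from chromone 5 and 4-acetoxyphenylboronic acid 6, which also delivers the acetate.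
3. Chromone 5 is closed from acetophenone 3 through its single ortho phenol. Before that, the C6''–O–C4' ether is made at the unchelated 5'-phenol of 1 with 1-bromo-4-iodobenzene; the bromine later becomes the boron of 9.
4. Ring order: the four benzene rings are bought; ring C'' is closed in step 2 (C2'' set in step 3) and ring C in step 6 (C2 set in step 7). Closure of 2'-hydroxychalcones is avoided because it is reversible and poorly enantioselective on unactivated enones, and an acetyl/formyl linker would self-condense.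

Key step: step 8

Assumption: Pd(OCOCF3)2 with a pyridine-oxazoline ligand is taken to select the same face of a chromone as of a cyclic enone, which assigns (R)-4-tert-butyl-2-(pyridin-2-yl)-4,5-dihydrooxazole, (R)-t-BuPyOx, to the 2S series; the sense is to be checked on 7 by circular dichroism and the antipodal ligand used if it is reversed.

**Route**

Step 1
Reactants: 1 2',5'-dihydroxy-4'-methoxyacetophenone; 2 1-bromo-4-iodobenzene (1.1 equiv)
Product: 3 1-[5-(4-bromophenoxy)-2-hydroxy-4-methoxyphenyl]ethan-1-one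
Conditions: CuI (10 mol%), picolinic acid (20 mol%), K3PO4 (2 equiv), DMSO, 80 °C, argon
Reagents that add atoms: none
Why: Ullmann-type copper-catalysed O-arylation: the unchelated 5'-phenoxide couples at the C–I bond, which reacts with copper far faster than C–Br, while the 2'-OH stays free because it is hydrogen-bonded to and flanked by the acetyl group, so the C6''–O–C4' ether and the bromine handle are installed together.

Step 2
Reactants: 3 1-[5-(4-bromophenoxy)-2-hydroxy-4-methoxyphenyl]ethan-1-one
Product: 5 6-(4-bromophenoxy)-7-methoxy-4H-chromen-4-one, via enaminone 4 (not isolated)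
Conditions: Me2NCH(OMe)2 (2 equiv), toluene, 90 °C; evaporate; conc. HCl, CH2Cl2, rt
Reagents that add atoms: N,N-dimethylformamide dimethyl acetal, COC(OC)N(C)C
Why: Condensation of the acetyl CH3 with the amide acetal gives the enaminone, and acid then lets the only phenol ortho to the acyl group add to the β-carbon and expel Me2NH (addition–elimination), closing ring C'' as a chromone with no regiochemical choice.

Step 3
Reactants: 5 6-(4-bromophenoxy)-7-methoxy-4H-chromen-4-one; 6 4-acetoxyphenylboronic acid (2 equiv)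
Product: 7 (S)-4-[6-(4-bromophenoxy)-7-methoxy-4-oxochroman-2-yl]phenyl acetate
Conditions: Pd(OCOCF3)2 (5 mol%), (R)-t-BuPyOx (6 mol%), NH4PF6 (30 mol%), H2O (5 equiv), ClCH2CH2Cl, 60 °C; recrystallise to raise enantiomeric purity
Reagents that add atoms: none
Why: Palladium-catalysed asymmetric conjugate addition of an arylboronic acid to a chromone: the aryl group passes from boron to the cationic divalent palladium–pyridine-oxazoline complex, C2''=C3'' inserts with the tert-butyl group of the (R)-ligand leaving only the Re face of C2'' open (hence 2''S), and water protonates the palladium enolate without base, so the flavanone cannot racemise by ring opening and the C–Br bond and acetate are untouched by the phosphine-free complex.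

Step 4
Reactants: 7 (S)-4-[6-(4-bromophenoxy)-7-methoxy-4-oxochroman-2-yl]phenyl acetate
Product: 8 (S)-4-{7-methoxy-4-oxo-6-[4-(4,4,5,5-tetramethyl-1,3,2-dioxaborolan-2-yl)phenoxy]chroman-2-yl}phenyl acetate
Conditions: B2pin2 (1.2 equiv), Pd(OAc)2 (2 mol%), 2-dicyclohexylphosphino-2',4',6'-triisopropylbiphenyl (XPhos, 4 mol%), potassium 2-ethylhexanoate (2.5 equiv), i-PrOAc, 35 °C
Reagents that add atoms: bis(pinacolato)diboron, CC1(C)OB(OC1(C)C)B1OC(C)(C)C(C)(C)O1
Why: Miyaura borylation: zerovalent palladium–XPhos inserts into the C–Br bond, the carboxylate-bound palladium aryl transmetalates with B2pin2 and reductive elimination gives the aryl boronate, and the soluble, weakly basic 2-ethylhexanoate lets this run near room temperature, so neither ring opening at C2'' nor acetate cleavage is expected.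

Step 5
Reactants: 8 (S)-4-{7-methoxy-4-oxo-6-[4-(4,4,5,5-tetramethyl-1,3,2-dioxaborolan-2-yl)phenoxy]chroman-2-yl}phenyl acetate
Product: 9 (S)-[4-({2-(4-acetoxyphenyl)-7-methoxy-4-oxochroman-6-yl}oxy)phenyl]boronic acid
Conditions: NaIO4 (3 equiv), THF/H2O 4:1, rt; then 1 M HCl, rt
Reagents that add atoms: water, O
Why: Oxidative removal of pinacol: the ester hydrolyses reversibly in aqueous acid and NaIO4 cleaves the liberated diol to acetone, pulling the equilibrium to the free boronic acid that the base-free conjugate addition needs, under acidic conditions that leave C2'' and the acetate alone.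

Step 6
Reactants: 10 2'-hydroxy-4'-methoxyacetophenone (paeonol)
Product: 12 7-methoxy-4H-chromen-4-one, via enaminone 11 (not isolated)
Conditions: Me2NCH(OMe)2 (2 equiv), toluene, 90 °C; evaporate; conc. HCl, CH2Cl2, rt
Reagents that add atoms: N,N-dimethylformamide dimethyl acetal, COC(OC)N(C)C
Why: The same enaminone formation and acid-promoted addition–elimination as in step 2, here on a substrate with a single phenol, closes ring C as 7-methoxychromone.

Step 7
Reactants: 9 (S)-[4-({2-(4-acetoxyphenyl)-7-methoxy-4-oxochroman-6-yl}oxy)phenyl]boronic acid; 12 7-methoxy-4H-chromen-4-one (3 equiv)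
Product: 13 (2S,2''S)-4'''-O-acetyl-5,5''-dideoxy-7,7''-di-O-methyltetrahydrohinokiflavone, i.e. 4-[(2S)-7-methoxy-6-{4-[(2S)-7-methoxy-4-oxochroman-2-yl]phenoxy}-4-oxochroman-2-yl]phenyl acetate
Conditions: Pd(OCOCF3)2 (10 mol%), (R)-t-BuPyOx (12 mol%), NH4PF6 (30 mol%), H2O (5 equiv), ClCH2CH2Cl, 60 °C; 9 added in portions
Reagents that add atoms: none
Why: The asymmetric conjugate addition of step 3 again, with the cheap chromone in excess: the (R)-ligand sets C2 as S (aryl to the Re face of C2) independently of C2'', which lies eleven bonds away, and the ketone, acetate and ether groups of 9 do not react with the divalent palladium aryl.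

Step 8
Reactants: 13 (2S,2''S)-4'''-O-acetyl-5,5''-dideoxy-7,7''-di-O-methyltetrahydrohinokiflavone
Product: 15 (2S,2''S)-4'''-O-acetyl-7,7''-di-O-methyltetrahydrohinokiflavone, via bis(trifluoroacetate) 14 (not isolated)
Conditions: [RuCl2(p-cymene)]2 (10 mol%), K2S2O8 (3 equiv), CF3CO2H/(CF3CO)2O 4:1, 60 °C; then ice-cold aq. NaHCO3, EtOAc
Reagents that add atoms: trifluoroacetic acid, OC(=O)C(F)(F)F
Why: Proposed new method: Ru(O2CCF3)2(p-cymene), formed in the flask, binds each flavanone carbonyl oxygen and cleaves the peri C5–H or C5''–H bond by carboxylate-assisted metalation to a five-membered ruthenacycle (Ru–O=C4–C4a–C5); K2S2O8 oxidises this divalent ruthenium aryl to tetravalent ruthenium, C–O reductive elimination with a trifluoroacetate ligand gives the aryl trifluoroacetates of 14, and aqueous work-up hydrolyses them to the chelated phenols of 15. The closest known reaction type is the ruthenium- or palladium-catalysed ketone-directed ortho C–H hydroxylation of aryl ketones, chromones and flavones in CF3CO2H/(CF3CO)2O; new here is its twofold use on 2-arylchroman-4-ones with acid-sensitive benzylic ether stereocentres, one site (C5'') being flanked by the aryloxy group on C6''. No ring is closed and no stereocentre is made; C2 and C2'' only have to survive, which is expected because the para substituents on rings B and B''' (aryloxy, acetoxy) are weak donors that give little help to C2–O1 ionisation, and the temperature is kept as low as conversion allows. Site selectivity comes from chelation: each ketone has one free ortho position only, the other (C8a, C8a'') bearing the ring oxygen, and no other aromatic C–H bond can reach a five-membered chelate. Chemoselectivity against oxidation of the ether-rich rings rests on the acetate on O4''' (no free phenol on ring B'''), on the electron-poor trifluoroacetate form in which the new oxygens stay until work-up, and on the acyl group carried by each methoxy-bearing ring.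

Step 9
Reactants: 15 (2S,2''S)-4'''-O-acetyl-7,7''-di-O-methyltetrahydrohinokiflavone
Product: 16 7,7''-di-O-methyltetrahydrohinokiflavone (2S,2''S)
Conditions: NH4OAc (8 equiv), MeOH/H2O 4:1, rt
Reagents that add atoms: none
Why: NH4OAc promotes methanolysis of the aryl acetate at near-neutral pH, where flavanones do not open to chalcones, so C2 and C2'' keep their configuration and the hydrogen-bonded 5- and 5''-hydroxyls are unaffected.

**Compound list**

1 | 2',5'-dihydroxy-4'-methoxyacetophenone | CC(=O)c1cc(O)c(OC)cc1O | starting material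
2 | 1-bromo-4-iodobenzene | Brc1ccc(I)cc1 | starting material
3 | 1-[5-(4-bromophenoxy)-2-hydroxy-4-methoxyphenyl]ethan-1-one | CC(=O)c1cc(Oc2ccc(Br)cc2)c(OC)cc1O | intermediate
4 | (E)-1-[5-(4-bromophenoxy)-2-hydroxy-4-methoxyphenyl]-3-(dimethylamino)prop-2-en-1-one | CN(C)/C=C/C(=O)c1cc(Oc2ccc(Br)cc2)c(OC)cc1O | intermediate (not isolated)
5 | 6-(4-bromophenoxy)-7-methoxy-4H-chromen-4-one | COc1cc2occc(=O)c2cc1Oc1ccc(Br)cc1 | intermediate
6 | 4-acetoxyphenylboronic acid | CC(=O)Oc1ccc(B(O)O)cc1 | starting material
7 | (S)-4-[6-(4-bromophenoxy)-7-methoxy-4-oxochroman-2-yl]phenyl acetate | COc1cc2c(cc1Oc1ccc(Br)cc1)C(=O)C[C@@H](c1ccc(OC(C)=O)cc1)O2 | intermediate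
8 | (S)-4-{7-methoxy-4-oxo-6-[4-(4,4,5,5-tetramethyl-1,3,2-dioxaborolan-2-yl)phenoxy]chroman-2-yl}phenyl acetate | COc1cc2c(cc1Oc1ccc(B3OC(C)(C)C(C)(C)O3)cc1)C(=O)C[C@@H](c1ccc(OC(C)=O)cc1)O2 | intermediate
9 | (S)-[4-({2-(4-acetoxyphenyl)-7-methoxy-4-oxochroman-6-yl}oxy)phenyl]boronic acid | COc1cc2c(cc1Oc1ccc(B(O)O)cc1)C(=O)C[C@@H](c1ccc(OC(C)=O)cc1)O2 | intermediate
10 | 2'-hydroxy-4'-methoxyacetophenone (paeonol) | CC(=O)c1ccc(OC)cc1O | starting material
11 | (E)-3-(dimethylamino)-1-(2-hydroxy-4-methoxyphenyl)prop-2-en-1-one | CN(C)/C=C/C(=O)c1ccc(OC)cc1O | intermediate (not isolated)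
12 | 7-methoxy-4H-chromen-4-one | COc1ccc2c(c1)occc2=O | intermediate
13 | (2S,2''S)-4'''-O-acetyl-5,5''-dideoxy-7,7''-di-O-methyltetrahydrohinokiflavone | COc1ccc2c(c1)O[C@H](c1ccc(Oc3c(OC)cc4c(c3)C(=O)C[C@@H](c3ccc(OC(C)=O)cc3)O4)cc1)CC2=O | intermediate
14 | 5,5''-bis(trifluoroacetate) of 15 | COc1cc(OC(=O)C(F)(F)F)c2c(c1)O[C@H](c1ccc(Oc3c(OC)cc4c(c3OC(=O)C(F)(F)F)C(=O)C[C@@H](c3ccc(OC(C)=O)cc3)O4)cc1)CC2=O | intermediate (not isolated)
15 | (2S,2''S)-4'''-O-acetyl-7,7''-di-O-methyltetrahydrohinokiflavone | COc1cc(O)c2c(c1)O[C@H](c1ccc(Oc3c(OC)cc4c(c3O)C(=O)C[C@@H](c3ccc(OC(C)=O)cc3)O4)cc1)CC2=O | intermediate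
16 | 7,7''-di-O-methyltetrahydrohinokiflavone (2S,2''S) | COc1cc(O)c2c(c1)O[C@H](c1ccc(Oc3c(OC)cc4c(c3O)C(=O)C[C@@H](c3ccc(O)cc3)O4)cc1)CC2=O | target

**Step count**

Total: 9 steps. Longest linear sequence: 8 steps (1 → 3 → 5 → 7 → 8 → 9 → 13 → 15 → 16); step 6 is the side branch.

**Steps most likely to fail**

1. Step 8 (the proposed new method). Metalation may stall at the hindered C5''–H so that mono-oxygenated material accumulates. The warm acid may open and reclose the pyranone rings through the C2–O1 bond and erode C2 or C2''; the resulting diastereomers would be hard to separate because the centres are remote. K2S2O8 may also degrade the oxygen-rich rings, or the acetate carbonyl may direct a stray oxygenation on ring B'''.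
Fallback (known chemistry), setting out from 5 and 12 and coming back at 15: the two oxygens are put in at the chromone stage, where ruthenium-catalysed C5 hydroxylation is an established reaction and no stereocentre is at risk. Chromone 5 with [RuCl2(p-cymene)]2 and PhI(OCOCF3)2 in CF3CO2H/(CF3CO)2O at 80 °C gives 6-(4-bromophenoxy)-7-methoxy-4-oxo-4H-chromen-5-yl trifluoroacetate F1, hydrolysed on work-up to 6-(4-bromophenoxy)-5-hydroxy-7-methoxy-4H-chromen-4-one F2. Chromone 12 likewise gives 7-methoxy-4-oxo-4H-chromen-5-yl trifluoroacetate F3 and then 5-hydroxy-7-methoxy-4H-chromen-4-one F4. F2 then follows steps 3 to 5. Addition of 6 under the conditions of step 3 gives (S)-4-[6-(4-bromophenoxy)-5-hydroxy-7-methoxy-4-oxochroman-2-yl]phenyl acetate F5, and borylation as in step 4 gives its pinacol boronate F6. Transesterification with methylboronic acid in CH2Cl2 containing 5% CF3CO2H (NaIO4 is avoided next to the free phenol) gives the boronic acid F7. Conjugate addition of F7 to F4 under the conditions of step 7 gives 15. The hydrogen-bonded 5-hydroxyls should make both chromones better acceptors.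

2. Step 7. Protodeboronation and homocoupling of the valuable boronic acid 9 may outrun its addition to the donor-deactivated chromone 12.
Fallback, setting out from 12 and 1 and coming back at 13: the order of assembly is inverted so that both conjugate additions use cheap boronic acids in excess and the diaryl ether is made late by mild oxidative copper coupling. Chromone 12 and 4-bromophenylboronic acid (2 equiv) with Pd(OCOCF3)2/(R)-t-BuPyOx give (S)-2-(4-bromophenyl)-7-methoxychroman-4-one F8. Borylation as in step 4 gives (S)-7-methoxy-2-[4-(4,4,5,5-tetramethyl-1,3,2-dioxaborolan-2-yl)phenyl]chroman-4-one F9, and cleavage as in step 5 gives (S)-[4-(7-methoxy-4-oxochroman-2-yl)phenyl]boronic acid F10. Separately, 1 with Me2NCH(OMe)2 (1.2 equiv, 75 °C, to limit O-methylation) gives (E)-1-(2,5-dihydroxy-4-methoxyphenyl)-3-(dimethylamino)prop-2-en-1-one F11, which HCl closes to 6-hydroxy-7-methoxy-4H-chromen-4-one F12. Chan–Lam coupling of F10 with F12 (Cu(OAc)2, pyridine, 4 Å sieves, CH2Cl2, air, rt) gives (S)-7-methoxy-6-[4-(7-methoxy-4-oxochroman-2-yl)phenoxy]-4H-chromen-4-one F13. Conjugate addition of 6 (2 equiv) to the chromone of F13 under the conditions of step 3 gives 13.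

3. Step 1. Arylation may occur at both phenols or at the C–Br end, or the hydroquinone-type phenoxide may be oxidised by traces of air in the presence of copper.
Fallback, setting out from 1 and coming back at 3: the ether is made by SNAr and the bromine introduced afterwards. Compound 1 and 1-fluoro-4-nitrobenzene (K2CO3, DMF, rt to 50 °C, argon) give 1-[2-hydroxy-4-methoxy-5-(4-nitrophenoxy)phenyl]ethan-1-one F14 through the more nucleophilic unchelated 5'-phenoxide. Reduction (Fe, NH4Cl, EtOH/H2O, 70 °C) gives 1-[5-(4-aminophenoxy)-2-hydroxy-4-methoxyphenyl]ethan-1-one F15. Diazotisation (NaNO2, aq. HBr, 0 °C) gives 4-(5-acetyl-4-hydroxy-2-methoxyphenoxy)benzenediazonium bromide F16, which the Sandmeyer reaction with CuBr at 60 °C converts into 3.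

**Further compounds**

F1 | step 8 | 6-(4-bromophenoxy)-7-methoxy-4-oxo-4H-chromen-5-yl trifluoroacetate | COc1cc2occc(=O)c2c(OC(=O)C(F)(F)F)c1Oc1ccc(Br)cc1
F2 | step 8 | 6-(4-bromophenoxy)-5-hydroxy-7-methoxy-4H-chromen-4-one | COc1cc2occc(=O)c2c(O)c1Oc1ccc(Br)cc1
F3 | step 8 | 7-methoxy-4-oxo-4H-chromen-5-yl trifluoroacetate | COc1cc(OC(=O)C(F)(F)F)c2c(c1)occc2=O
F4 | step 8 | 5-hydroxy-7-methoxy-4H-chromen-4-one | COc1cc(O)c2c(c1)occc2=O
F5 | step 8 | (S)-4-[6-(4-bromophenoxy)-5-hydroxy-7-methoxy-4-oxochroman-2-yl]phenyl acetate | COc1cc2c(c(O)c1Oc1ccc(Br)cc1)C(=O)C[C@@H](c1ccc(OC(C)=O)cc1)O2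
F6 | step 8 | (S)-4-{5-hydroxy-7-methoxy-4-oxo-6-[4-(4,4,5,5-tetramethyl-1,3,2-dioxaborolan-2-yl)phenoxy]chroman-2-yl}phenyl acetate | COc1cc2c(c(O)c1Oc1ccc(B3OC(C)(C)C(C)(C)O3)cc1)C(=O)C[C@@H](c1ccc(OC(C)=O)cc1)O2
F7 | step 8 | (S)-[4-({2-(4-acetoxyphenyl)-5-hydroxy-7-methoxy-4-oxochroman-6-yl}oxy)phenyl]boronic acid | COc1cc2c(c(O)c1Oc1ccc(B(O)O)cc1)C(=O)C[C@@H](c1ccc(OC(C)=O)cc1)O2
F8 | step 7 | (S)-2-(4-bromophenyl)-7-methoxychroman-4-one | COc1ccc2c(c1)O[C@H](c1ccc(Br)cc1)CC2=O
F9 | step 7 | (S)-7-methoxy-2-[4-(4,4,5,5-tetramethyl-1,3,2-dioxaborolan-2-yl)phenyl]chroman-4-one | COc1ccc2c(c1)O[C@H](c1ccc(B3OC(C)(C)C(C)(C)O3)cc1)CC2=O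
F10 | step 7 | (S)-[4-(7-methoxy-4-oxochroman-2-yl)phenyl]boronic acid | COc1ccc2c(c1)O[C@H](c1ccc(B(O)O)cc1)CC2=O
F11 | step 7 | (E)-1-(2,5-dihydroxy-4-methoxyphenyl)-3-(dimethylamino)prop-2-en-1-one | CN(C)/C=C/C(=O)c1cc(O)c(OC)cc1O
F12 | step 7 | 6-hydroxy-7-methoxy-4H-chromen-4-one | COc1cc2occc(=O)c2cc1O
F13 | step 7 | (S)-7-methoxy-6-[4-(7-methoxy-4-oxochroman-2-yl)phenoxy]-4H-chromen-4-one | COc1ccc2c(c1)O[C@H](c1ccc(Oc3cc4c(=O)ccoc4cc3OC)cc1)CC2=O
F14 | step 1 | 1-[2-hydroxy-4-methoxy-5-(4-nitrophenoxy)phenyl]ethan-1-one | CC(=O)c1cc(Oc2ccc([N+](=O)[O-])cc2)c(OC)cc1O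
F15 | step 1 | 1-[5-(4-aminophenoxy)-2-hydroxy-4-methoxyphenyl]ethan-1-one | CC(=O)c1cc(Oc2ccc(N)cc2)c(OC)cc1O
F16 | step 1 | 4-(5-acetyl-4-hydroxy-2-methoxyphenoxy)benzenediazonium bromide | CC(=O)c1cc(Oc2ccc([N+]#N)cc2)c(OC)cc1O.[Br-]
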